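## Retrosynthetic overview

1. Target ⇒ (C15–Cl → OAc; C11–CO2H → H) ⇒ γ,δ-unsaturated acid. The key disconnection is C9–C11, made by an Ireland–Claisen [3,3] shift of a C7β allylic ester, which sets C9 and places the Δ7 olefin.
2. Allylic ester ⇒ Mitsunobu union (inversion at C7) of a decalin allylic alcohol (7α-OH, Δ8) with a C6 chloro acid that carries C13.
3. Allylic alcohol ⇒ Wharton transposition of the epoxide of a Δ7-9-one decalin. Ring A of that enone ⇒ HAT-initiated radical closure (C3–C4) of an isopropenyl group onto an aldehyde.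
4. Ring B is bought as (R)-carvone 1 (supplies C5). C10 is built by two α′-alkylations (Me, then allyl → CH2CH2CHO). Ring order: B (bought), then A.
5. Chloro acid ⇒ (S)-citronellol 2 (supplies C13) by chlorination and oxidative cleavage.

Convention and assumption: bicyclic compounds carry labdane numbering (C10 = ring-fusion carbon with the angular methyl, C5 = ring-fusion CH, C4 = gem-dimethyl carbon, C3 = carbinol carbon, C9–C8–C7–C6 run round ring B from C10 to C5; β = face of the C10 methyl, α = face of H-5). (R)-(−)-Carvone and (S)-(−)-β-citronellol are bought as single enantiomers. The route has not been run; selectivities are predictions from analogy.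

## Route

Step 1
Reactants: 1 (R)-(−)-carvone
Product: 4 (5R,6RS)-2,6-dimethyl-5-(prop-1-en-2-yl)cyclohex-2-en-1-one (6-methylcarvone; C6 epimers), via lithium dienolate 3 (not isolated)
Conditions: LDA, THF, −78 °C; then MeI, −78 → 0 °C
Reagents that add atoms: iodomethane, CI
Why: Kinetic α′-deprotonation and SN2 methylation of the cross-conjugated lithium dienolate (enolate alkylation); the new centre is an inconsequential epimer mixture because it is re-enolised in step 2.

Step 2
Reactants: 4 6-methylcarvone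
Product: 6 (5S,6S)-2,6-dimethyl-6-(prop-2-en-1-yl)-5-(prop-1-en-2-yl)cyclohex-2-en-1-one (allyl trans to isopropenyl), via lithium dienolate 5 (not isolated)
Conditions: LDA, THF, −78 °C; then allyl bromide, −78 °C → rt
Reagents that add atoms: allyl bromide, C=CCBr
Why: Enolate alkylation creating the quaternary centre (future C10): allyl bromide attacks the face anti to the neighbouring isopropenyl group, so allyl (future C1–C3) ends trans and the methyl (future C20) cis to it, as a trans-decalin requires.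

Step 3
Reactants: 6 allyl enone
Product: 7 3-[(1S,6S)-1,3-dimethyl-2-oxo-6-(prop-1-en-2-yl)cyclohex-3-en-1-yl]propanal
Conditions: PdCl2(PhCN)2 (cat.), CuCl2·2H2O (cat.), AgNO2 (cat.), t-BuOH/MeNO2, O2 (1 atm), rt
Reagents that add atoms: dioxygen, O=O
Why: Aldehyde-selective (anti-Markovnikov) nitrite-modified Wacker oxidation acts only on the monosubstituted alkene (the 1,1-disubstituted isopropenyl group and the enone are inert); no stereocentre is touched.

Step 4
Reactants: 7 keto aldehyde
Product: 8 (4aS,6S,8aS)-6-hydroxy-2,5,5,8a-tetramethyl-4a,5,6,7,8,8a-hexahydronaphthalen-1(4H)-one (3β-hydroxy-4,4,8,10-tetramethyl-trans-decal-7-en-9-one)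
Conditions: Fe(acac)3 (20 mol %), PhSiH3, EtOH, 60 °C, Ar, dilute
Reagents that add atoms: none
Why: Metal-hydride HAT turns the isopropenyl group Markovnikov-selectively into the tertiary C4 radical, which closes ring A by 6-exo addition to the aldehyde through a chair with both tether bonds equatorial on ring B (trans-decalin dictated by C5/C10) and the C=O pseudo-equatorial, giving the gem-dimethyl group and the equatorial 3β-alcohol.

Step 5
Reactants: 8 hydroxy enone
Product: 9 7α,8α-epoxy-3β-hydroxy-4,4,8,10-tetramethyl-trans-decalin-9-one (epoxide oxygen anti to the C10 methyl)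
Conditions: 30 % H2O2, NaOH (cat.), MeOH, 0 °C → rt
Reagents that add atoms: hydrogen peroxide, OO
Why: Weitz–Scheffer nucleophilic epoxidation: hydroperoxide adds axially to C7 on the α-face and the enolate closes on the same face, away from the axial C10 methyl.

Step 6
Reactants: 9 epoxy ketone
Product: 12 4,4,8,10-tetramethyl-trans-decal-8-ene-3β,7α-diol, via epoxy hydrazone 10 (not isolated), via hydroxy alkenyldiazene 11 (not isolated)
Conditions: N2H4·H2O, AcOH (cat.), MeOH, 0 °C → rt
Reagents that add atoms: none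
Why: Wharton transposition: hydrazone formation, epoxide opening and loss of N2 give the Δ8(9) allylic alcohol; the C7–O bond is never broken, so the alcohol is 7α.

Step 7
Reactants: 2 (S)-(−)-β-citronellol
Product: 14 (6S)-8-chloro-2,6-dimethyloct-2-ene ((S)-citronellyl chloride), via alkoxyphosphonium chloride 13 (not isolated)
Conditions: PPh3, NCS, CH2Cl2, 0 °C → rt
Reagents that add atoms: N-chlorosuccinimide, ClN1C(=O)CCC1=O
Why: Appel-type chlorination (SN2 at the primary carbon) leaves the remote stereocentre untouched; the chloride is an enolate-proof placeholder for the C15 acetate.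

Step 8
Reactants: 14 (S)-citronellyl chloride
Product: 16 (4S)-6-chloro-4-methylhexanoic acid, via (4S)-6-chloro-4-methylhexanal 15 (not isolated)
Conditions: RuCl3·xH2O (cat.), NaIO4, MeCN/EtOAc/H2O, rt
Reagents that add atoms: sodium periodate, [Na+].[O-]I(=O)(=O)=O; water, O
Why: RuO4 oxidative cleavage of the trisubstituted alkene gives the acid and acetone; the stereocentre is remote.

Step 9
Reactants: 12 diol; 16 chloro acid
Product: 18 3β-hydroxy-4,4,8,10-tetramethyl-trans-decal-8-en-7β-yl (4S)-6-chloro-4-methylhexanoate, via alkoxyphosphonium carboxylate 17 (not isolated)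
Conditions: PPh3, DIAD, THF, 0 °C → rt
Reagents that add atoms: none
Why: Mitsunobu esterification: SN2 attack of the carboxylate on the activated allylic C7 oxyphosphonium inverts C7 (7α → 7β), while the neopentyl 3β-OH cannot undergo SN2 and stays free.

Step 10
Reactants: 18 allylic ester
Product: 21 (13S)-15-chloro-3β-hydroxy-11-carboxylabd-7-ene (CO2H on C11; C11 epimers), via bis-TMS ketene acetal 19 (not isolated), via bis-TMS rearranged ester 20 (not isolated)
Conditions: LDA (3 equiv), TMSCl–Et3N, THF, −78 °C → rt, then 65 °C; 1 M HCl work-up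
Reagents that add atoms: none
Why: Key step, Ireland–Claisen [3,3]-sigmatropic rearrangement: the ketene acetal carbon is delivered suprafacially from the 7β C–O bond to the β-face of C9, forming C9–C11 (H-9 α) and moving the olefin to Δ7; the 3-OH is masked in situ as its TMS ether and the C11 configuration is irrelevant.

Step 11
Reactants: 21 acid
Product: 23 (13S)-15-chlorolabd-7-en-3β-ol, via Barton ester 22 (not isolated)
Conditions: N-hydroxypyridine-2-thione, DCC, DMAP (cat.), CH2Cl2, rt, dark; then t-BuSH, hν (W lamp), PhH, rt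
Reagents that add atoms: none
Why: Barton reductive radical decarboxylation: the C11 radical is quenched by the thiol faster than it can attack the homoallylic olefin, and the C11 stereocentre is erased.

Step 12
Reactants: 23 chloro alcohol
Product: 24 (13S)-3β-hydroxylabd-7-en-15-yl acetate (target)
Conditions: CsOAc, NaI (cat.), DMF, 80 °C
Reagents that add atoms: caesium acetate, [Cs+].CC([O-])=O
Why: Iodide-assisted SN2 displacement of the primary chloride by acetate leaves the hindered secondary 3β-OH and the trisubstituted olefin untouched.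

## Compound list

1 | (R)-(−)-carvone | CC(=C)[C@@H]1CC=C(C)C(=O)C1 | starting material
2 | (S)-(−)-β-citronellol | OCC[C@@H](C)CCC=C(C)C | starting material
3 | lithium dienolate of 1 (C6-deprotonated) | [Li]OC1=C[C@H](C(C)=C)CC=C1C | intermediate
4 | (5R,6RS)-2,6-dimethyl-5-(prop-1-en-2-yl)cyclohex-2-en-1-one | O=C1C(C)=CC[C@@H](C(C)=C)C1C | intermediate
5 | lithium dienolate of 4 | [Li]OC1=C(C)[C@H](C(C)=C)CC=C1C | intermediate
6 | (5S,6S)-2,6-dimethyl-6-(prop-2-en-1-yl)-5-(prop-1-en-2-yl)cyclohex-2-en-1-one | O=C1C(C)=CC[C@@H](C(C)=C)[C@]1(C)CC=C | intermediate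
7 | 3-[(1S,6S)-1,3-dimethyl-2-oxo-6-(prop-1-en-2-yl)cyclohex-3-en-1-yl]propanal | O=C1C(C)=CC[C@@H](C(C)=C)[C@]1(C)CCC=O | intermediate
8 | (4aS,6S,8aS)-6-hydroxy-2,5,5,8a-tetramethyl-4a,5,6,7,8,8a-hexahydronaphthalen-1(4H)-one | O=C1C(C)=CC[C@H]2C(C)(C)[C@@H](O)CC[C@]12C | intermediate
9 | 7α,8α-epoxy-3β-hydroxy-4,4,8,10-tetramethyl-trans-decalin-9-one | O=C1[C@]2(C)O[C@@H]2C[C@H]3C(C)(C)[C@@H](O)CC[C@]13C | intermediate
10 | hydrazone of 9 | NN=C1[C@]2(C)O[C@@H]2C[C@H]3C(C)(C)[C@@H](O)CC[C@]13C | intermediate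
11 | 9-diazenyl-4,4,8,10-tetramethyl-trans-decal-8-ene-3β,7α-diol | N=NC1=C(C)[C@H](O)C[C@H]2C(C)(C)[C@@H](O)CC[C@]12C | intermediate
12 | 4,4,8,10-tetramethyl-trans-decal-8-ene-3β,7α-diol | C1=C(C)[C@H](O)C[C@H]2C(C)(C)[C@@H](O)CC[C@]12C | intermediate
13 | {[(3S)-3,7-dimethyloct-6-en-1-yl]oxy}triphenylphosphonium chloride | CC(C)=CCC[C@H](C)CCO[P+](c1ccccc1)(c1ccccc1)c1ccccc1.[Cl-] | intermediate
14 | (6S)-8-chloro-2,6-dimethyloct-2-ene | ClCC[C@@H](C)CCC=C(C)C | intermediate
15 | (4S)-6-chloro-4-methylhexanal | ClCC[C@@H](C)CCC=O | intermediate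
16 | (4S)-6-chloro-4-methylhexanoic acid | ClCC[C@@H](C)CCC(=O)O | intermediate
17 | 7α-(triphenylphosphoniooxy) derivative of 12, (4S)-6-chloro-4-methylhexanoate salt | C1=C(C)[C@H](O[P+](c3ccccc3)(c3ccccc3)c3ccccc3)C[C@H]2C(C)(C)[C@@H](O)CC[C@]12C.[O-]C(=O)CC[C@H](C)CCCl | intermediate
18 | 3β-hydroxy-4,4,8,10-tetramethyl-trans-decal-8-en-7β-yl (4S)-6-chloro-4-methylhexanoate | C1=C(C)[C@@H](OC(=O)CC[C@H](C)CCCl)C[C@H]2C(C)(C)[C@@H](O)CC[C@]12C | intermediate
19 | trimethylsilyl ketene acetal of 18, 3-O-TMS ether | C1=C(C)[C@@H](OC(O[Si](C)(C)C)=CC[C@H](C)CCCl)C[C@H]2C(C)(C)[C@@H](O[Si](C)(C)C)CC[C@]12C | intermediate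
20 | trimethylsilyl ester and 3-O-TMS ether of 21 | ClCC[C@@H](C)CC(C(=O)O[Si](C)(C)C)[C@H]1C(C)=CC[C@H]2C(C)(C)[C@@H](O[Si](C)(C)C)CC[C@]12C | intermediate
21 | (13S)-15-chloro-3β-hydroxy-11-carboxylabd-7-ene (C11 epimers) | ClCC[C@@H](C)CC(C(=O)O)[C@H]1C(C)=CC[C@H]2C(C)(C)[C@@H](O)CC[C@]12C | intermediate
22 | 2-thioxopyridin-1(2H)-yl ester (Barton ester) of 21 | ClCC[C@@H](C)CC(C(=O)ON1C=CC=CC1=S)[C@H]2C(C)=CC[C@H]3C(C)(C)[C@@H](O)CC[C@]23C | intermediate
23 | (13S)-15-chlorolabd-7-en-3β-ol; (2S,4aR,5S,8aR)-5-[(3S)-5-chloro-3-methylpentyl]-1,1,4a,6-tetramethyl-1,2,3,4,4a,5,8,8a-octahydronaphthalen-2-ol | ClCC[C@@H](C)CC[C@H]1C(C)=CC[C@H]2C(C)(C)[C@@H](O)CC[C@]12C | intermediate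
24 | (13S)-3β-hydroxylabd-7-en-15-yl acetate; (3S)-5-[(1S,4aR,6S,8aR)-6-hydroxy-2,5,5,8a-tetramethyl-1,4,4a,5,6,7,8,8a-octahydronaphthalen-1-yl]-3-methylpentyl acetate | CC(=O)OCC[C@@H](C)CC[C@H]1C(C)=CC[C@H]2C(C)(C)[C@@H](O)CC[C@]12C | target

## Step count and risks

Total step count: 12. Longest linear sequence: 10 (steps 1–6 and 9–12, from 1 to 24).

The three steps most likely to fail:

Step 3 (aldehyde-selective Wacker; the regiochemistry may erode toward the methyl ketone). The fallback sets out from 6 and comes back at 7. The monosubstituted allyl terminus is hydroborated with disiamylborane (the 1,1-disubstituted isopropenyl group and the hindered enone react far more slowly) to bis(3-methylbutan-2-yl){3-[(1S,6S)-1,3-dimethyl-2-oxo-6-(prop-1-en-2-yl)cyclohex-3-en-1-yl]propyl}borane F1. This is oxidised in the same flask with NaBO3·4H2O to (5S,6S)-6-(3-hydroxypropyl)-2,6-dimethyl-5-(prop-1-en-2-yl)cyclohex-2-en-1-one F2, and Dess–Martin oxidation then gives 7.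

Step 4 (HAT ring closure onto the aldehyde; the yield and the C3 ratio are the least precedented point of the route). The fallback sets out from 7 and comes back at 8. The cyclisation is run without regard to the C3 outcome, giving 8 mixed with its epimer 3α-hydroxy-4,4,8,10-tetramethyl-trans-decal-7-en-9-one F3. The mixture is oxidised (Dess–Martin periodinane) to 4,4,8,10-tetramethyl-trans-decal-7-ene-3,9-dione F4. The saturated C3 ketone is then reduced chemoselectively (NaBH4, MeOH/CH2Cl2, −78 °C; the α-methyl enone next to the quaternary C10 is much slower), hydride entering axially from the α-face to give the equatorial 3β-alcohol 8. C3 is then set by substrate-controlled hydride delivery instead of by the radical transition state.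

Step 6 (Wharton reaction on a ketone flanked by two fully substituted carbons; hydrazone formation may be slow and hydrazine may open the epoxide). The fallback sets out from 8 and comes back at 18, by-passing 9, 12 and the Mitsunobu step. Luche reduction (NaBH4, CeCl3, MeOH; hydride enters anti to the C10 methyl) gives 4,4,8,10-tetramethyl-trans-decal-7-ene-3β,9β-diol F5. A rhenium-oxo catalysed suprafacial 1,3-transposition of the allylic alcohol (Ph3SiOReO3 cat., Et2O, 0 °C), driven toward the less congested isomer, gives 4,4,8,10-tetramethyl-trans-decal-8-ene-3β,7β-diol F6. DCC/DMAP esterification with 16 at the allylic 7β-OH (the neopentyl 3β-OH acylates more slowly) gives 18.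

## Further compounds

F1 | step 3 | bis(3-methylbutan-2-yl){3-[(1S,6S)-1,3-dimethyl-2-oxo-6-(prop-1-en-2-yl)cyclohex-3-en-1-yl]propyl}borane | O=C1C(C)=CC[C@@H](C(C)=C)[C@]1(C)CCCB(C(C)C(C)C)C(C)C(C)C
F2 | step 3 | (5S,6S)-6-(3-hydroxypropyl)-2,6-dimethyl-5-(prop-1-en-2-yl)cyclohex-2-en-1-one | O=C1C(C)=CC[C@@H](C(C)=C)[C@]1(C)CCCO
F3 | step 4 | 3α-hydroxy-4,4,8,10-tetramethyl-trans-decal-7-en-9-one (C3 epimer of 8) | O=C1C(C)=CC[C@H]2C(C)(C)[C@H](O)CC[C@]12C
F4 | step 4 | 4,4,8,10-tetramethyl-trans-decal-7-ene-3,9-dione | O=C1C(C)=CC[C@H]2C(C)(C)C(=O)CC[C@]12C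
F5 | step 6 | 4,4,8,10-tetramethyl-trans-decal-7-ene-3β,9β-diol | O[C@H]1C(C)=CC[C@H]2C(C)(C)[C@@H](O)CC[C@]12C
F6 | step 6 | 4,4,8,10-tetramethyl-trans-decal-8-ene-3β,7β-diol | C1=C(C)[C@@H](O)C[C@H]2C(C)(C)[C@@H](O)CC[C@]12C
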